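**Plan**
Retrosynthesis: the C2' hydrogen of ring B is traced back to a CO2Me group and the ring A propanoic acid to an allyl group. Ring B is then cut at C1'-C6' and C2'-C3', the ether O-C4' bond is cut as an O-alkylation at an sp3 carbon, and the ynoate C-CO2Me bond as a carbonylation.
Enabling feature: in ring B the oxygen-bearing carbons C3', C4', C5' and the C6' methine are contiguous and map onto a 1,1,2,3-tetraoxygenated butadiene. C1' (propanoate chain) and the C2' methine map onto the two alkyne carbons of a 2-ynoate.
Forward: ring A is bought as 4-allyl-2,6-dimethoxyphenol and its oxygen is alkylated with a chloroacetoacetate, which is converted into the vinylketene acetal. Ring B is closed by [4+2] cycloaddition and aromatized; the phenol is then methylated, the allyl group oxidized to the acid, the esters hydrolysed and the aryl carboxyl group removed.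
Stereochemistry: the target is achiral and has no stereocentre; the stereogenic elements met on the way (one enolizable centre, enol ether and ketene acetal geometry, one ketal carbon) are all erased.

Key step: step 5

Remark: the enol ether and the diene made from it are carried as mixtures of double-bond isomers, since both geometries end in the same aromatic ring.

**Route**

Step 1
Reactants: 1 4-allyl-2,6-dimethoxyphenol; 2 methyl 2-chloro-3-oxobutanoate (methyl 2-chloroacetoacetate, racemic)
Product: 3 methyl 2-(4-allyl-2,6-dimethoxyphenoxy)-3-oxobutanoate (racemic)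
Conditions: K2CO3, acetone, reflux
Reagents that add atoms: none
Why: Williamson-type SN2 O-alkylation in which the phenoxide of 1 displaces chloride from the doubly carbonyl-activated sp3 carbon of 2, the standard entry to 2-aryloxyacetoacetates, so the ether oxygen is attached to the future C4' without any aryl-oxygen coupling.

Step 2
Reactants: 3 methyl 2-(4-allyl-2,6-dimethoxyphenoxy)-3-oxobutanoate
Product: 5 methyl 2-(4-allyl-2,6-dimethoxyphenoxy)-3-methoxybut-2-enoate (E/Z mixture), via dimethyl ketal 4 (not isolated)
Conditions: HC(OMe)3, H2SO4 (cat.), MeOH, rt to 50 °C, then removal of volatiles under gentle heating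
Reagents that add atoms: trimethyl orthoformate, COC(OC)OC
Why: Acid-catalysed ketalization with the orthoester followed by loss of methanol toward the ester is the standard preparation of 3-methoxy-2-enoates from 2-substituted acetoacetates, and the usual acid-induced cyclodehydration of aryloxyacetoacetates to benzofurans cannot occur because both ortho positions of ring A carry methoxy groups.

Step 3
Reactants: 5 methyl 2-(4-allyl-2,6-dimethoxyphenoxy)-3-methoxybut-2-enoate
Product: 7 2-(4-allyl-2,6-dimethoxyphenoxy)-1,3-dimethoxy-1-(trimethylsilyloxy)buta-1,3-diene (mixture of ketene acetal isomers), via lithium dienolate 6 (not isolated)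
Conditions: LiN(i-Pr)2, THF, −78 °C; then TMSCl, −78 °C to rt; non-aqueous work-up, used crude
Reagents that add atoms: chlorotrimethylsilane, C[Si](C)(C)Cl
Why: Kinetic γ-deprotonation of a 3-methoxy-2-enoate by the amide base and O-silylation of the extended enolate is the standard preparation of 1-alkoxy-1-silyloxy vinylketene acetals, and the allyl group and the aryl ethers should not be attacked by LiN(i-Pr)2 at −78 °C.

Step 4
Reactants: 8 methyl pent-4-ynoate
Product: 9 dimethyl hex-2-ynedioate
Conditions: CO (1 atm), PdCl2 (cat.), CuCl2 (2 equiv), NaOAc (2 equiv), MeOH, rt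
Reagents that add atoms: carbon monoxide, [C-]#[O+]; methanol, CO
Why: Palladium-catalysed oxidative alkoxycarbonylation of a terminal alkyne, in which an alkynyl complex of divalent palladium inserts CO and is cleaved by methanol while CuCl2 returns zerovalent palladium to the divalent state, so the alkyne is carboxylated without a strong base that would enolize the ester.

Step 5
Reactants: 7 2-(4-allyl-2,6-dimethoxyphenoxy)-1,3-dimethoxy-1-(trimethylsilyloxy)buta-1,3-diene; 9 dimethyl hex-2-ynedioate
Product: 12 methyl 3-(4-allyl-2,6-dimethoxyphenoxy)-2-hydroxy-4-methoxy-6-(3-methoxy-3-oxopropyl)benzoate, via cyclohexa-1,4-diene silyl methyl ketal 10 (not isolated), via aryl trimethylsilyl ether 11 (not isolated)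
Conditions: 7 (1.5 equiv, crude), 9 (1 equiv), toluene, sealed tube, 110 °C; then 1 M HCl, THF, rt
Reagents that add atoms: none
Why: The electron-rich vinylketene acetal 7 and the electron-poor ynoate 9 should undergo a thermal, normal-demand, asynchronous [4+2] cycloaddition in which the diene CH2 terminus (future C6') bonds first to the β-carbon of the ynoate (future C1') and the ketene acetal carbon (future C3') then bonds to the ester-bearing α-carbon (future C2'); the closest known reaction type is the Diels-Alder benzannulation of 1,1,3-trioxygenated butadienes with alkynoates to give resorcylates. Ring B is closed as a six-membered carbocycle by this intermolecular cycloaddition, both C-C bonds forming in one operation from a four-carbon and a two-carbon component. The 1,4-cyclohexadiene 10 then expels methanol from its ketal carbon together with a hydrogen of the ring CH2 group to reach the aromatic silyl ether 11, and the acidic work-up cleaves the O-Si bond to give the hydrogen-bonded salicylate 12. No stereocentre remains, because the only one formed (the ketal carbon of 10) is destroyed on aromatization. The step needs regioselectivity, which is secured because the largest HOMO coefficient lies on the unsubstituted CH2 terminus (raised by the donor oxygens at positions 1, 1 and 3) and the largest LUMO coefficient on the β-carbon of the single conjugated ester; it also needs chemoselectivity, which is secured because the allyl group and the remote saturated ester are not activated dienophiles.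

Step 6
Reactants: 12 methyl 3-(4-allyl-2,6-dimethoxyphenoxy)-2-hydroxy-4-methoxy-6-(3-methoxy-3-oxopropyl)benzoate
Product: 13 methyl 3-(4-allyl-2,6-dimethoxyphenoxy)-2,4-dimethoxy-6-(3-methoxy-3-oxopropyl)benzoate
Conditions: MeI, K2CO3, DMF, 40 °C
Reagents that add atoms: iodomethane, CI
Why: Williamson O-methylation of the salicylate phenol under carbonate conditions in a dipolar aprotic solvent, which should leave both esters and the allyl group untouched.

Step 7
Reactants: 13 methyl 3-(4-allyl-2,6-dimethoxyphenoxy)-2,4-dimethoxy-6-(3-methoxy-3-oxopropyl)benzoate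
Product: 15 methyl 3-[4-(3-hydroxypropyl)-2,6-dimethoxyphenoxy]-2,4-dimethoxy-6-(3-methoxy-3-oxopropyl)benzoate, via B-alkyl-9-borabicyclononane 14 (not isolated)
Conditions: 9-BBN, THF, 0 °C to rt; then NaBO3·4H2O, H2O, rt
Reagents that add atoms: 9-BBN, B1C2CCCC1CCC2 (its boron bicycle stays only in 14); sodium perborate, [Na+].[O-]OB=O (oxygen of the alcohol)
Why: Anti-Markovnikov hydroboration of the terminal alkene with the bulky 9-BBN, which does not reduce esters at room temperature, followed by C-B oxidation with the mild perborate, which spares the methyl esters, should give the primary alcohol.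

Step 8
Reactants: 15 methyl 3-[4-(3-hydroxypropyl)-2,6-dimethoxyphenoxy]-2,4-dimethoxy-6-(3-methoxy-3-oxopropyl)benzoate
Product: 17 3-{4-[2,6-dimethoxy-3-(methoxycarbonyl)-4-(3-methoxy-3-oxopropyl)phenoxy]-3,5-dimethoxyphenyl}propanoic acid, via aldehyde 16 (not isolated)
Conditions: TEMPO (cat.), PhI(OAc)2 (2.2 equiv), MeCN/H2O, rt
Reagents that add atoms: water, O
Why: Nitroxyl (oxoammonium) catalysed oxidation with PhI(OAc)2 in aqueous acetonitrile takes a primary alcohol through the aldehyde 16 and its hydrate to the carboxylic acid without chlorinating or oxidizing the electron-rich rings.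

Step 9
Reactants: 17 3-{4-[2,6-dimethoxy-3-(methoxycarbonyl)-4-(3-methoxy-3-oxopropyl)phenoxy]-3,5-dimethoxyphenyl}propanoic acid
Product: 18 6-(2-carboxyethyl)-3-[4-(2-carboxyethyl)-2,6-dimethoxyphenoxy]-2,4-dimethoxybenzoic acid
Conditions: KOH (excess), DMSO/H2O, 100 °C; then aqueous HCl to pH 2
Reagents that add atoms: potassium hydroxide, [K+].[OH-]
Why: Saponification by acyl substitution with hydroxide, in which the side-chain ester cleaves readily and the doubly ortho-substituted benzoate should yield under the forcing aqueous DMSO conditions, to which the aryl ethers are inert.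

Step 10
Reactants: 18 6-(2-carboxyethyl)-3-[4-(2-carboxyethyl)-2,6-dimethoxyphenoxy]-2,4-dimethoxybenzoic acid
Product: 19 Apteniol E, 3,3'-[oxybis(3,5-dimethoxy-4,1-phenylene)]dipropanoic acid
Conditions: Ag2CO3 (20 mol %), AcOH (cat.), DMSO, 120 °C
Reagents that add atoms: none
Why: Silver-catalysed protodecarboxylation of ortho-substituted benzoic acids (loss of CO2 from the monovalent silver carboxylate and protonation of the arylsilver species) should remove only the aryl carboxyl group next to the methoxy group, since the two alkyl carboxylic acids do not decarboxylate without an oxidant.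

**Compound list**
1 | 4-allyl-2,6-dimethoxyphenol | C=CCc1cc(OC)c(O)c(OC)c1 | starting material
2 | methyl 2-chloro-3-oxobutanoate (racemic) | CC(=O)C(Cl)C(=O)OC | starting material
3 | methyl 2-(4-allyl-2,6-dimethoxyphenoxy)-3-oxobutanoate (racemic) | CC(=O)C(Oc1c(OC)cc(CC=C)cc1OC)C(=O)OC | intermediate
4 | methyl 2-(4-allyl-2,6-dimethoxyphenoxy)-3,3-dimethoxybutanoate (racemic, not isolated) | CC(OC)(OC)C(Oc1c(OC)cc(CC=C)cc1OC)C(=O)OC | intermediate
5 | methyl 2-(4-allyl-2,6-dimethoxyphenoxy)-3-methoxybut-2-enoate (E/Z mixture) | CC(OC)=C(Oc1c(OC)cc(CC=C)cc1OC)C(=O)OC | intermediate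
6 | lithium dienolate of 5 (not isolated) | [Li+].C=C(OC)C(Oc1c(OC)cc(CC=C)cc1OC)=C(OC)[O-] | intermediate
7 | 2-(4-allyl-2,6-dimethoxyphenoxy)-1,3-dimethoxy-1-(trimethylsilyloxy)buta-1,3-diene (mixture of ketene acetal isomers) | C=C(OC)C(Oc1c(OC)cc(CC=C)cc1OC)=C(OC)O[Si](C)(C)C | intermediate
8 | methyl pent-4-ynoate | C#CCCC(=O)OC | starting material
9 | dimethyl hex-2-ynedioate | COC(=O)C#CCCC(=O)OC | intermediate
10 | methyl 5-(4-allyl-2,6-dimethoxyphenoxy)-4,6-dimethoxy-2-(3-methoxy-3-oxopropyl)-6-(trimethylsilyloxy)cyclohexa-1,4-diene-1-carboxylate (racemic, not isolated) | COC(=O)CCC1=C(C(=O)OC)C(OC)(O[Si](C)(C)C)C(Oc2c(OC)cc(CC=C)cc2OC)=C(OC)C1 | intermediate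
11 | methyl 3-(4-allyl-2,6-dimethoxyphenoxy)-4-methoxy-6-(3-methoxy-3-oxopropyl)-2-(trimethylsilyloxy)benzoate (not isolated) | COC(=O)CCc1cc(OC)c(Oc2c(OC)cc(CC=C)cc2OC)c(O[Si](C)(C)C)c1C(=O)OC | intermediate
12 | methyl 3-(4-allyl-2,6-dimethoxyphenoxy)-2-hydroxy-4-methoxy-6-(3-methoxy-3-oxopropyl)benzoate | COC(=O)CCc1cc(OC)c(Oc2c(OC)cc(CC=C)cc2OC)c(O)c1C(=O)OC | intermediate
13 | methyl 3-(4-allyl-2,6-dimethoxyphenoxy)-2,4-dimethoxy-6-(3-methoxy-3-oxopropyl)benzoate | COC(=O)CCc1cc(OC)c(Oc2c(OC)cc(CC=C)cc2OC)c(OC)c1C(=O)OC | intermediate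
14 | methyl 3-{4-[3-(9-borabicyclo[3.3.1]nonan-9-yl)propyl]-2,6-dimethoxyphenoxy}-2,4-dimethoxy-6-(3-methoxy-3-oxopropyl)benzoate (not isolated) | COC(=O)CCc1cc(OC)c(Oc2c(OC)cc(CCCB3C4CCCC3CCC4)cc2OC)c(OC)c1C(=O)OC | intermediate
15 | methyl 3-[4-(3-hydroxypropyl)-2,6-dimethoxyphenoxy]-2,4-dimethoxy-6-(3-methoxy-3-oxopropyl)benzoate | COC(=O)CCc1cc(OC)c(Oc2c(OC)cc(CCCO)cc2OC)c(OC)c1C(=O)OC | intermediate
16 | methyl 3-[2,6-dimethoxy-4-(3-oxopropyl)phenoxy]-2,4-dimethoxy-6-(3-methoxy-3-oxopropyl)benzoate (not isolated) | COC(=O)CCc1cc(OC)c(Oc2c(OC)cc(CCC=O)cc2OC)c(OC)c1C(=O)OC | intermediate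
17 | 3-{4-[2,6-dimethoxy-3-(methoxycarbonyl)-4-(3-methoxy-3-oxopropyl)phenoxy]-3,5-dimethoxyphenyl}propanoic acid | COC(=O)CCc1cc(OC)c(Oc2c(OC)cc(CCC(=O)O)cc2OC)c(OC)c1C(=O)OC | intermediate
18 | 6-(2-carboxyethyl)-3-[4-(2-carboxyethyl)-2,6-dimethoxyphenoxy]-2,4-dimethoxybenzoic acid | OC(=O)CCc1cc(OC)c(Oc2c(OC)cc(CCC(=O)O)cc2OC)c(OC)c1C(=O)O | intermediate
19 | Apteniol E, 3,3'-[oxybis(3,5-dimethoxy-4,1-phenylene)]dipropanoic acid | COc1cc(CCC(=O)O)cc(OC)c1Oc1c(OC)cc(CCC(=O)O)cc1OC | target

**Step count**
Total: 10 steps. Longest linear sequence: 9 steps (steps 1, 2, 3, 5, 6, 7, 8, 9, 10, from phenol 1); step 4 is a one-step branch.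

**Steps most likely to fail**

Step 5. Desilylation or thermal decomposition of the hindered, fully substituted diene may outrun the cycloaddition, because a β-alkyl ynoate is only a moderately reactive dienophile. The fallback sets out from diene 7 and comes back at phenol 12; it replaces the alkyne by its more reactive allene isomer. Methyl 4-chloro-4-oxobutanoate is treated with Et3N and methyl (triphenylphosphoranylidene)acetate in CH2Cl2 (Wittig reaction of the ketene formed in the flask) to give dimethyl hexa-2,3-dienedioate F1. Diene 7 should add across the ester-conjugated double bond of F1 with the same orientation at lower temperature (toluene, 60 to 80 °C), the CH2 terminus bonding to the central allene carbon, to give the alkylidenecyclohexene cycloadduct F2. On the HCl work-up F2 should lose methanol and shift its exocyclic double bond into the ring, passing through silyl ether 11 to phenol 12.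

Step 2. Ketalization of the hindered α-aryloxy ketone may stall, and acid-induced retro-Claisen loss of the acetyl group may compete in acidic methanol. The fallback sets out from keto ester 3 and comes back at methyl ether 13; it carries the oxygen at the future C5' as a silyl ether instead of a methyl ether. TMSCl and Et3N (THF, rt) should convert 3 into methyl 2-(4-allyl-2,6-dimethoxyphenoxy)-3-(trimethylsilyloxy)but-2-enoate F3. LiN(i-Pr)2 and then TMSCl (THF, −78 °C) should give 2-(4-allyl-2,6-dimethoxyphenoxy)-1-methoxy-1,3-bis(trimethylsilyloxy)buta-1,3-diene F4. Heating F4 with ynoate 9 as in step 5 should give the cyclohexa-1,4-diene cycloadduct F5 and, after loss of methanol, the aromatic bis(trimethylsilyl ether) F6. HCl work-up should give methyl 3-(4-allyl-2,6-dimethoxyphenoxy)-2,4-dihydroxy-6-(3-methoxy-3-oxopropyl)benzoate F7, and excess MeI with K2CO3 in DMF should methylate both phenols to give 13.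

Step 9. Hydroxide attack at the ester carbonyl on C2', which is flanked by the C3' methoxy group and the C1' side chain, may be too slow, so that only the side-chain ester is cleaved. The fallback sets out from 17 and comes back at 18 without any new compound. It moves the cleavage from the shielded acyl carbon to the unhindered O-methyl carbon: SN2 dealkylation with LiI in pyridine at reflux, followed by acidification with HCl, should cleave both methyl esters and leave the aryl methyl ethers intact at this temperature.

**Further compounds**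
F1 | step 5 | dimethyl hexa-2,3-dienedioate (racemic) | COC(=O)C=C=CCC(=O)OC
F2 | step 5 | methyl 3-(4-allyl-2,6-dimethoxyphenoxy)-2,4-dimethoxy-6-(3-methoxy-3-oxopropylidene)-2-(trimethylsilyloxy)cyclohex-3-ene-1-carboxylate (mixture of isomers) | COC(=O)CC=C1CC(OC)=C(Oc2c(OC)cc(CC=C)cc2OC)C(OC)(O[Si](C)(C)C)C1C(=O)OC
F3 | step 2 | methyl 2-(4-allyl-2,6-dimethoxyphenoxy)-3-(trimethylsilyloxy)but-2-enoate (E/Z mixture) | CC(O[Si](C)(C)C)=C(Oc1c(OC)cc(CC=C)cc1OC)C(=O)OC
F4 | step 2 | 2-(4-allyl-2,6-dimethoxyphenoxy)-1-methoxy-1,3-bis(trimethylsilyloxy)buta-1,3-diene (mixture of ketene acetal isomers) | C=C(O[Si](C)(C)C)C(Oc1c(OC)cc(CC=C)cc1OC)=C(OC)O[Si](C)(C)C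
F5 | step 2 | methyl 5-(4-allyl-2,6-dimethoxyphenoxy)-6-methoxy-2-(3-methoxy-3-oxopropyl)-4,6-bis(trimethylsilyloxy)cyclohexa-1,4-diene-1-carboxylate (racemic) | COC(=O)CCC1=C(C(=O)OC)C(OC)(O[Si](C)(C)C)C(Oc2c(OC)cc(CC=C)cc2OC)=C(O[Si](C)(C)C)C1
F6 | step 2 | methyl 3-(4-allyl-2,6-dimethoxyphenoxy)-6-(3-methoxy-3-oxopropyl)-2,4-bis(trimethylsilyloxy)benzoate | COC(=O)CCc1cc(O[Si](C)(C)C)c(Oc2c(OC)cc(CC=C)cc2OC)c(O[Si](C)(C)C)c1C(=O)OC
F7 | step 2 | methyl 3-(4-allyl-2,6-dimethoxyphenoxy)-2,4-dihydroxy-6-(3-methoxy-3-oxopropyl)benzoate | COC(=O)CCc1cc(O)c(Oc2c(OC)cc(CC=C)cc2OC)c(O)c1C(=O)OC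
F0 | step 9 | none | none
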